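**Assumption:** phloroisobutyrophenone and (R)-(−)-linalool (high-ee grade) are catalogue items. Terpene carbons keep linalool numbering (C1=C2 vinyl, C3 carbinol, C6=C7 alkene, C8 the oxidised E-methyl). "Far-side C–O" is the ring carbonyl/enol next to the ring CH that later carries the two prenyls; "acyl-side C–O" is the one next to the isobutyryl-bearing carbon.

**Retrosynthetic overview**
1. Tomoeone A ⇒ gem-diprenylation of the only free ring CH of spiro acyl-trione diol 8; the prenyls go on last so no other alkene is present during hydration.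
2. 8 ⇒ Markovnikov (HAT) hydration of the single C7=C8 alkene of spiro-cyclohexene 6.
3. 6 ⇒ Knoevenagel condensation / intramolecular Diels–Alder of phloroisobutyrophenone 3 with (R)-8-oxolinalool 2 (diene C(spiro)=C8–C7=C6, dienophile C1=C2).
4. 2 ⇒ allylic oxidation of (R)-linalool 1, the only source of chirality.
5. Ring order: acyl-trione ring (bought as the arene), then cyclopentane and spiro-cyclohexane together in the cycloaddition.

**Step 1**
Reactants: 1 (R)-(−)-linalool
Product: 2 (2E,6R)-6-hydroxy-2,6-dimethylocta-2,7-dienal (8-oxolinalool)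
Conditions: SeO2 (1.3 equiv), 1,4-dioxane/H2O (20:1), 80 °C
Reagents that add atoms: selenium dioxide, O=[Se]=O
Why: Riley allylic oxidation (ene reaction then [2,3]-sigmatropic shift) selectively oxidises the E-methyl of the trisubstituted alkene to the (E)-enal; the vinyl group has no allylic C–H and the C3 stereocentre is not touched.

**Step 2**
Reactants: 2 (2E,6R)-6-hydroxy-2,6-dimethylocta-2,7-dienal; 3 phloroisobutyrophenone (2 equiv)
Product: 6 spiro-cyclohexene Diels–Alder adduct, via vinyl o-quinone methide 4 (not isolated), via 2H-chromene 5 (not isolated)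
Conditions: pyridine (0.05 M), 110 °C, 8 h; then 170 °C, sealed tube, 12–24 h; chromatography
Reagents that add atoms: none
Why: Knoevenagel condensation (loss of water) gives the vinyl o-quinone methide, which is stored reversibly as the 2H-chromene (oxa-6π electrocyclisation) until it undergoes an irreversible intramolecular Diels–Alder reaction of the 1,3,8-nonatriene type forming C6–C2 and C(spiro)–C1; the E-diene with a three-atom tether favours trans fusion, the C3 centre places CH3 pseudo-equatorial and OH pseudo-axial in the forming cyclopentane (setting C2 and C6), and the spiro centre follows from the methide geometry that turns the far-side C=O inward and keeps the chelated isobutyryl side away from the tether, with minor diastereomers removed by chromatography.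

**Step 3**
Reactants: 6 spiro-cyclohexene Diels–Alder adduct
Product: 8 spiro acyl-trione diol, via tertiary hydroperoxide 7 (not isolated)
Conditions: Co(acac)2 (0.2 equiv), PhSiH3 (2.5 equiv), O2 (1 atm), iPrOH/THF, 0 °C → rt; then PPh3
Reagents that add atoms: dioxygen, O=O
Why: Mukaiyama hydration (HAT to C8, then O2 capture of the tertiary C7 radical) is Markovnikov on the only C=C present, and O2 approaches anti to the axial acyl-side carbonyl on the spiro carbon (1,3-diaxial to C7), giving equatorial OH cis to H-6 and axial CH3.

**Step 4**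
Reactants: 8 spiro acyl-trione diol; 9 prenyl bromide (2.5 equiv)
Product: 11 Tomoeone A, via mono-C-prenyl compound 10 (not isolated)
Conditions: NaOMe (3.5 equiv), MeOH, 0 °C → rt; then 1 M HCl work-up
Reagents that add atoms: prenyl bromide, CC(C)=CCBr
Why: Twofold C-alkylation of the vinylogous-acid carbon (lupulone-type geminal prenylation) occurs at the only ring carbon still carrying hydrogen; the tertiary alcohols are not alkylated and no stereocentre is involved.

**Compound list**
1 | (R)-(−)-linalool, (3R)-3,7-dimethylocta-1,6-dien-3-ol | CC(C)=CCC[C@](C)(C=C)O | starting material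
2 | (2E,6R)-6-hydroxy-2,6-dimethylocta-2,7-dienal | O=C/C(C)=C/CC[C@](C)(C=C)O | intermediate
3 | phloroisobutyrophenone, 2-methyl-1-(2,4,6-trihydroxyphenyl)propan-1-one | CC(C)C(=O)c1c(O)cc(O)cc1O | starting material
4 | vinyl o-quinone methide: Knoevenagel dienone with the exocyclic C=C8 bond having C7 cis to the far-side C=O, 6E, 3R | C=C[C@](C)(O)CC/C=C(C)/C=C1\C(=O)C=C(O)C(C(=O)C(C)C)=C1O | intermediate
5 | 2H-chromene: 1-[5,7-dihydroxy-2-[(3R)-3-hydroxy-3-methylpent-4-en-1-yl]-3-methyl-2H-chromen-6-yl]-2-methylpropan-1-one, both C2 epimers | C=C[C@](C)(O)CCC1Oc2cc(O)c(C(=O)C(C)C)c(O)c2C=C1C | intermediate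
6 | spiro-cyclohexene Diels–Alder adduct: (1R,3aR,7aS)-1-hydroxy-1,4-dimethyl-2,3,3a,7a-tetrahydro-1H,7H-indene spiro-fused at C6 to C4 of 2-isobutyryl-3,5-dihydroxycyclohexa-2,5-dienone; trans-fused, OH trans to H-7a, far-side C–O cis to H-3a | O=C1C=C(O)[C@@]2(C[C@H]3[C@@H](CC[C@@]3(C)O)C(C)=C2)C(O)=C1C(=O)C(C)C | intermediate
7 | tertiary hydroperoxide: 6 with H added at C8 and OOH at C7 (indane C4), OOH cis to H-3a | O=C1C=C(O)[C@@]2(C[C@H]3[C@@H](CC[C@@]3(C)O)[C@](C)(OO)C2)C(O)=C1C(=O)C(C)C | intermediate
8 | spiro acyl-trione diol: (1R,3aR,4R,7aS)-1,4-dihydroxy-1,4-dimethyl-octahydroindene spiro-fused at C6 to C4 of 2-isobutyryl-3,5-dihydroxycyclohexa-2,5-dienone; trans-fused, both OH and the far-side C–O on the face of H-3a, both CH3 and the acyl-side C–O on the face of H-7a | O=C1C=C(O)[C@@]2(C[C@H]3[C@@H](CC[C@@]3(C)O)[C@](C)(O)C2)C(O)=C1C(=O)C(C)C | intermediate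
9 | prenyl bromide, 1-bromo-3-methylbut-2-ene | CC(C)=CCBr | starting material
10 | mono-C-prenyl compound: 8 carrying one prenyl on the free ring carbon (enol form) | O=C1C(CC=C(C)C)=C(O)[C@@]2(C[C@H]3[C@@H](CC[C@@]3(C)O)[C@](C)(O)C2)C(O)=C1C(=O)C(C)C | intermediate
11 | Tomoeone A: 8 with two prenyls on the ring carbon between the far-side C=O and the enol carbon; hydrindane 1R,3aR,4R,7aS, spiro carbon S in the drawn tautomer | CC(C)=CCC1(CC=C(C)C)C(=O)[C@@]2(C[C@H]3[C@@H](CC[C@@]3(C)O)[C@](C)(O)C2)C(=O)C(C(=O)C(C)C)=C1O | target

**Totals**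
Total steps: 4. Longest linear sequence: 4 (1 → 2 → 6 → 8 → 11).

**Three steps most likely to fail**

Step 2 (Knoevenagel / intramolecular Diels–Alder). This cascade is a design proposal, not a known reaction on this substrate. The aromatic 2H-chromene may act as a sink, the tertiary allylic alcohol may suffer oxa-Michael addition or ionisation at 170 °C, and selectivity over ring fusion, face and spiro centre may be modest, so the yield of the single diastereomer 6 could be low. Fallback, setting out from 3 (with 2) and returning at 11: 3 is first dearomatised by Pd-catalysed double allylation (allyl methyl carbonate, Pd(PPh3)4, THF) to the gem-diallyl acyl-trione F1, which cannot aromatise to a chromene. Condensation of F1 with 2 (EDDA, toluene, 110–140 °C) then gives, through a mobile 2H-pyran/dienone equilibrium, the gem-diallyl spiro-cyclohexene F2 by the same intramolecular Diels–Alder reaction; the spiro-epimer ratio would have to be re-determined. HAT hydration (Mn(dpm)3, PhSiH3, O2, iPrOH; then PPh3) of the trisubstituted ring alkene in preference to the monosubstituted allyl groups gives the gem-diallyl diol F3. Cross-metathesis with 2-methyl-2-butene (Grubbs II, 40 °C) turns both allyl groups into prenyl groups and gives 11.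

Step 3 (Mukaiyama hydration). The free, electron-rich, metal-chelating enolised trione with its ring C–H may be oxidised under Co/O2, and the face selectivity at C7 is argued, not proven. Fallback, setting out from 6 and returning at 8: 6 is masked with Ac2O/pyridine (no DMAP, tertiary OH untouched) as the bis(enol acetate) F4. The same HAT hydration on this non-chelating, less oxidisable substrate gives the hydrated bis(enol acetate) F5, and K2CO3/MeOH methanolysis returns 8.

Step 4 (geminal diprenylation). O-alkylation and incomplete second alkylation can erode the yield. Fallback, setting out from 8 and returning at 11: base-free Pd-catalysed Tsuji–Trost prenylation (prenyl methyl carbonate, Pd(PPh3)4, THF, rt to 50 °C) uses a π-prenyl-palladium electrophile that the soft carbon nucleophile attacks at carbon at the unsubstituted terminus. It passes through the same mono-prenyl compound 10 and makes no new compound.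

**Further compounds**
F1 | step 2 | gem-diallyl acyl-trione, 4,4-diallyl-3,5-dihydroxy-2-isobutyrylcyclohexa-2,5-dienone | C=CCC1(CC=C)C(O)=CC(=O)C(C(=O)C(C)C)=C1O
F2 | step 2 | gem-diallyl spiro-cyclohexene (diallyl analogue of the cycloadduct, same configuration as 6) | C=CCC1(CC=C)C(=O)[C@@]2(C[C@H]3[C@@H](CC[C@@]3(C)O)C(C)=C2)C(=O)C(C(=O)C(C)C)=C1O
F3 | step 2 | gem-diallyl diol (diallyl analogue of 11) | C=CCC1(CC=C)C(=O)[C@@]2(C[C@H]3[C@@H](CC[C@@]3(C)O)[C@](C)(O)C2)C(=O)C(C(=O)C(C)C)=C1O
F4 | step 3 | bis(enol acetate) of 6 | O=C1C=C(OC(C)=O)[C@@]2(C[C@H]3[C@@H](CC[C@@]3(C)O)C(C)=C2)C(OC(C)=O)=C1C(=O)C(C)C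
F5 | step 3 | hydrated bis(enol acetate), bis-acetate of 8 | O=C1C=C(OC(C)=O)[C@@]2(C[C@H]3[C@@H](CC[C@@]3(C)O)[C@](C)(O)C2)C(OC(C)=O)=C1C(=O)C(C)C
F0 | step 4 | none | none
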